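| flask | Z | Q | remark | time |
|---|---|---|---|---|
| north-east | 0.010 M | 0.93 mM (held) | the very flask that is asked about, followed so far |  |
| east | 0.020 M | 0.93 mM (held) | run made earlier |  |
| flask | 0.010 M | 0.93 mM (held) |  | 25 h |

| run | time / h | L / % | Z / % |
|---|---|---|---|
| north-east | 0.333 | 0 | 46.6 |
| north-east | 0.667 | 2.9 | 35.5 |
| north-east | 1.00 | 2.6 | 27.9 |
| north-east | 1.50 | 6.4 | 17.8 |
| north-east | 2.50 | 11.0 | 0 |
| north-east | 5.00 | 17.3 | 0 |
| east | 4.00 | 7.9 | 33.8 |
| east | 8.00 | 12.8 | 0 |
| east | 12.0 | 14.7 | 1.1 |
| east | 15.0 | 15.4 | 0.8 |
| east | 20.0 | 15.5 | 0 |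
| east | 25.0 | 14.5 | 0.1 |

(standard deviation of a reading: 0.5 percentage points)
- the L standing at 25 h, as a percentage of the Z charged
- concentration of J in solution at 2.5 h, in percent of saturation
- the change that raises the amount of L at 25 h, in percent of the Z charged most ("none" if none brings more than 2 percentage points) (Saturday's / Wednesday's / Thursday's / Tuesday's / none)
- amount of L at 25 h, in percent of the Z charged, after Thursday's
- Saturday's: doubling the transfer coefficient of Q, all else as stated
- Wednesday's: doubling the solubility of Z, all else as stated
- Thursday's: doubling the dissolution coefficient of Z, all else as stated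
- Tuesday's: doubling the saturation concentration of Q, all else as stated
- as a solid, counted per litre of solution: Z
- at the start none of Q is in solution
- at the start none of Z is in solution
- J is what Q becomes in solution

1. Slowness shows in L: the north-east flask still gains L at 5.00 h, though Z already reads 0% at 2.50 h. Q is held, so Z is the limiting reagent.

2. Fold the givens into one number, the saturation load 9.30%: the Q-saturated solution's J as a fraction of the charge. For the east run it is 4.65%.

3. My end state: the north-east flask gains 11.0% in its first 2.50 h and 6.3 percentage points in the next. Continuing that ratio gives 25.7%, against the east plateau of 15.5%. One doubling of the load is thus worth 10 points, more than the 2 points threshold. Tuesday's doubles the load again, so my own reckoning picks it, where the forecast below says none.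

4. Is one number enough? Both runs hold Q at 0.93 mM, so the gas side is untested. J was not read, so my own reckoning gives no figure for sat; the forecast below does give one. Z is down to 46.6% by 0.333 h, so I leave Thursday's at my y.

The forecast: 21%, 20%, none, 21%. “The other changes seem unlikely to improve selectivity, so I choose none, tentatively.”

The flask gives 22.1%, 56.6%, Tuesday's, 21.9%. The forecast's sat stands 37 points too low.

    Q ⇌ J, rate k1*(csat - [J]) (kL = 0.0251 min⁻¹)
    X + J → L (k = 3.32 M⁻¹ min⁻¹)
    X → D (k = 0.00383 min⁻¹)
    J → G (k = 4.73 × 10⁻⁴ min⁻¹)
    X + L → E (k = 0.476 M⁻¹ min⁻¹)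
    Z ⇌ X, rate k6*(cs6 - [X]) while solid is left; crystals form when [X] > cs6 (solubility = 6.00 mM, k = 0.101 min⁻¹)

East to flask, a doubling of the load gains 6.6 points. Tuesday's takes the load to 18.6% and adds 13 points, reaching 34.8%, more than the 28.7% that gain gives: gas and charge don't trade evenly, so one number wasn't enough.

On the charge side it still serves. With 0.0040 M of Z the load is 23.2%, which gives 30.8%. The neighbour flask gives 29.9%.

The runs stem from a simulated flask for substances that don't exist.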